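**Plan**
- Numbering: C1 is the benzylic CH2 on the 3,4-dihydroxyphenyl ring, C7 the benzylic CH2 on the 4-hydroxyphenyl ring; O3 carries the acetate and O5 is free. The C2–C6 segment with its (3S,5S)-anti oxygens is C2-symmetric, and both flanking carbons are benzylic.
- Retrosynthesis: remove the acetyl and benzyl groups, then cut C1–C2 and C6–C7 to two benzylic Grignard reagents and (2R,4R)-1,2:4,5-diepoxypentane.
- The diepoxide goes back to (2R,4R)-1,5-dichloropentane-2,4-diol, and this to 1,5-dichloropentane-2,4-dione by reduction of both carbonyls (C3–H and C5–H); the dione comes from chloroacetyl chloride and vinyl acetate.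
- Forward: no carbocycle is built; two oxiranes are closed and then opened one at a time. C6–C7 is joined first, O5 is benzylated, C1–C2 is joined, O3 is acetylated, and hydrogenolysis finishes.
- Stereochemistry: both carbinol centres come from one (S)-BINAP–ruthenium hydrogenation; no later step breaks a bond at C3 or C5.

Key step: step 3

Assumption: the sense of induction follows the BINAP–ruthenium model in which (S)-BINAP gives the (R)-chlorohydrin from 4-chloro-3-oxobutanoate esters; on that basis (S)-BINAP is assigned to the (2R,4R)-diol, and the rotation of 7 should be checked before scale-up.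

**Route**

Step 1
Reactants: 1 chloroacetyl chloride; 2 vinyl acetate
Product: 5 bis(1,5-dichloropentane-2,4-dionato)copper, via 4-chloro-2-(chloroacetyl)-3-oxobutanal 3 (not isolated), via 1,5-dichloropentane-2,4-dione 4 (not isolated)
Conditions: AlCl3 (3 equiv), 1 (3 equiv), CHCl3, 0 °C; add 2, then 50 °C; ice/aq HCl; aq Cu(OAc)2, rt, filter
Reagents that add atoms: copper diacetate, CC(=O)[O-].CC(=O)[O-].[Cu+2]
Why: Friedel–Crafts-type acylation of the enol ester at its CH2 carbon, a second acylation of the resulting β-acetoxyvinyl ketone at the same carbon and hydrolytic retro-Claisen deformylation of the triacylmethane 3 on work-up should give the 1,3-diketone 4, which is caught as its neutral chelate of divalent copper and so separated from tar.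

Step 2
Reactants: 5 bis(1,5-dichloropentane-2,4-dionato)copper
Product: 4 1,5-dichloropentane-2,4-dione
Conditions: 10% aq H2SO4, Et2O, rt
Reagents that add atoms: none
Why: Protonolysis of the copper β-diketonate by a strong mineral acid (acid decomplexation) should release the pure diketone into the ether layer while CuSO4 stays in water.

Step 3
Reactants: 4 1,5-dichloropentane-2,4-dione
Product: 7 (2R,4R)-1,5-dichloropentane-2,4-diol, via (4R)-1,5-dichloro-4-hydroxypentan-2-one 6 (not isolated)
Conditions: H2 (85 bar), [RuCl2((S)-BINAP)]2·NEt3 (0.2 mol%), MeOH, 80 °C; recrystallise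
Reagents that add atoms: none
Why: Under H2 the precatalyst becomes a monohydride of divalent ruthenium that binds 4 as an O,O-chelate through both carbonyl oxygens and delivers hydride to the carbonyl carbon inside that chelate; the hydroxy ketone 6 so formed re-enters the cycle bound through its hydroxyl and remaining carbonyl. This is the Noyori asymmetric hydrogenation of β-diketones to anti-1,3-diols, the class that also covers pentane-2,4-dione and 4-chloro-3-oxobutanoates. No ring closes and no skeletal bond forms; only the C–H bonds at the two carbinol carbons (C3 and C5 of the target) are made. Both centres are set by the (S)-BINAP ligand alone: the first reduction fixes the carbinol of 6 and the second, under the same catalyst control, repeats that sense, giving the anti diol, which is (2R,4R) because CH2Cl outranks the central CH2. The step needs carbonyl reduction without C–Cl hydrogenolysis and a high anti-to-meso ratio; the 1,3-dicarbonyl array provides the bidentate binding the catalyst requires, the homogeneous ruthenium hydride in neutral methanol leaves alkyl chlorides alone, and the elevated temperature suppresses competing chloride coordination. Because the minor enantiomer of 6 is drained into the meso diol, the anti diol should be enriched in enantiopurity (Horeau-type amplification), and crystallisation removes the meso isomer.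

Step 4
Reactants: 7 (2R,4R)-1,5-dichloropentane-2,4-diol
Product: 9 (2R,4R)-1,2:4,5-diepoxypentane, via (2R)-1-chloro-3-[(2R)-oxiran-2-yl]propan-2-ol 8 (not isolated)
Conditions: KOH (powdered, 5 equiv), Et2O, rt; distil
Reagents that add atoms: none
Why: Twofold intramolecular Williamson etherification (3-exo-tet SN2 of each alkoxide on its neighbouring CH2Cl) closes both oxiranes without touching the C–O bonds at the stereocentres, so the R,R configuration is carried over unchanged.

Step 5
Reactants: 9 (2R,4R)-1,2:4,5-diepoxypentane; 10 4-(benzyloxy)benzyl chloride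
Product: 12 (2S)-4-[4-(benzyloxy)phenyl]-1-[(2R)-oxiran-2-yl]butan-2-ol, via 4-(benzyloxy)benzylmagnesium chloride 11 (not isolated)
Conditions: Mg, THF, 0 °C (10 → 11, dilute); add slowly to 9 (1.5 equiv), CuI (10 mol%), THF, −40 °C; aq NH4Cl
Reagents that add atoms: none
Why: Copper-catalysed Grignard opening of a terminal epoxide occurs by SN2 attack at the unsubstituted CH2 (forming C6–C7), and because 9 is C2-symmetric either oxirane gives the same mono-adduct, over-addition being held back by the excess of 9 and slow addition at low temperature.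

Step 6
Reactants: 12 (2S)-4-[4-(benzyloxy)phenyl]-1-[(2R)-oxiran-2-yl]butan-2-ol
Product: 13 (2R)-2-{(2S)-2-(benzyloxy)-4-[4-(benzyloxy)phenyl]butyl}oxirane
Conditions: NaH, BnBr, Bu4NI (cat.), THF, 0 °C → rt
Reagents that add atoms: benzyl bromide, BrCc1ccccc1
Why: Williamson benzylation of the only hydroxyl (O5) should outrun attack of the alkoxide on the oxirane, since that would need a 4-exo or 5-endo closure, and it marks O5 so that the later acetate can go only to O3.

Step 7
Reactants: 14 3,4-bis(benzyloxy)benzaldehyde
Product: 15 [3,4-bis(benzyloxy)phenyl]methanol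
Conditions: NaBH4, MeOH/THF, 0 °C
Reagents that add atoms: none
Why: Borohydride reduction of an aromatic aldehyde to the benzylic alcohol is routine and leaves aryl benzyl ethers untouched.

Step 8
Reactants: 15 [3,4-bis(benzyloxy)phenyl]methanol
Product: 16 3,4-bis(benzyloxy)benzyl chloride
Conditions: SOCl2, CH2Cl2, 0 °C → rt
Reagents that add atoms: thionyl chloride, O=S(Cl)Cl
Why: Deoxychlorination of an electron-rich benzylic alcohol through its chlorosulfite is fast at low temperature and gives the chloride needed for magnesium insertion.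

Step 9
Reactants: 13 (2R)-2-{(2S)-2-(benzyloxy)-4-[4-(benzyloxy)phenyl]butyl}oxirane; 16 3,4-bis(benzyloxy)benzyl chloride
Product: 18 (3S,5S)-5-(benzyloxy)-1-[3,4-bis(benzyloxy)phenyl]-7-[4-(benzyloxy)phenyl]heptan-3-ol, via 3,4-bis(benzyloxy)benzylmagnesium chloride 17 (not isolated)
Conditions: Mg, THF, 0 °C (16 → 17, dilute, 2.5 equiv); 13, CuI (15 mol%), THF, −30 → 0 °C; aq NH4Cl
Reagents that add atoms: none
Why: A second copper-catalysed Grignard opening at the terminal oxirane carbon forms C1–C2 and frees O3 as the only hydroxyl, the C3 configuration being retained because no bond at that carbon is broken.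

Step 10
Reactants: 18 (3S,5S)-5-(benzyloxy)-1-[3,4-bis(benzyloxy)phenyl]-7-[4-(benzyloxy)phenyl]heptan-3-ol
Product: 19 (3S,5S)-5-(benzyloxy)-1-[3,4-bis(benzyloxy)phenyl]-7-[4-(benzyloxy)phenyl]heptan-3-yl acetate
Conditions: Ac2O, pyridine, DMAP (cat.), CH2Cl2, rt
Reagents that add atoms: acetic anhydride, CC(=O)OC(C)=O
Why: DMAP-catalysed acylation of the single free secondary alcohol puts the acetate on O3 with no regiochemical choice, since O5 and all phenols are benzylated.

Step 11
Reactants: 19 (3S,5S)-5-(benzyloxy)-1-[3,4-bis(benzyloxy)phenyl]-7-[4-(benzyloxy)phenyl]heptan-3-yl acetate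
Product: 20 (3S,5S)-1-(3,4-dihydroxyphenyl)-5-hydroxy-7-(4-hydroxyphenyl)heptan-3-yl acetate (CNP0249634.1)
Conditions: H2 (1 atm), Pd(OH)2/C, EtOAc, rt
Reagents that add atoms: none
Why: Catalytic hydrogenolysis cleaves the four O–benzyl bonds under neutral, aprotic conditions, which should leave the non-benzylic acetate in place and give no base or acid to drive a 1,3-acetyl shift from O3 to O5.

**Compound list**
1 | chloroacetyl chloride | O=C(Cl)CCl | starting material
2 | vinyl acetate | C=COC(C)=O | starting material
3 | 4-chloro-2-(chloroacetyl)-3-oxobutanal | O=CC(C(=O)CCl)C(=O)CCl | intermediate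
4 | 1,5-dichloropentane-2,4-dione | O=C(CCl)CC(=O)CCl | intermediate
5 | bis(1,5-dichloropentane-2,4-dionato)copper, Cu(C5H5Cl2O2)2 | ClCC(=O)C=C([O-])CCl.ClCC(=O)C=C([O-])CCl.[Cu+2] | intermediate
6 | (4R)-1,5-dichloro-4-hydroxypentan-2-one | O=C(CCl)C[C@@H](O)CCl | intermediate
7 | (2R,4R)-1,5-dichloropentane-2,4-diol | O[C@@H](CCl)C[C@@H](O)CCl | intermediate
8 | (2R)-1-chloro-3-[(2R)-oxiran-2-yl]propan-2-ol | O[C@@H](CCl)C[C@@H]1CO1 | intermediate
9 | (2R,4R)-1,2:4,5-diepoxypentane | C1O[C@@H]1C[C@@H]1CO1 | intermediate
10 | 4-(benzyloxy)benzyl chloride | ClCc1ccc(OCc2ccccc2)cc1 | starting material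
11 | 4-(benzyloxy)benzylmagnesium chloride | Cl[Mg]Cc1ccc(OCc2ccccc2)cc1 | intermediate
12 | (2S)-4-[4-(benzyloxy)phenyl]-1-[(2R)-oxiran-2-yl]butan-2-ol | O[C@@H](CCc1ccc(OCc2ccccc2)cc1)C[C@@H]1CO1 | intermediate
13 | (2R)-2-{(2S)-2-(benzyloxy)-4-[4-(benzyloxy)phenyl]butyl}oxirane | c1ccccc1CO[C@@H](CCc1ccc(OCc2ccccc2)cc1)C[C@@H]1CO1 | intermediate
14 | 3,4-bis(benzyloxy)benzaldehyde | O=Cc1ccc(OCc2ccccc2)c(OCc2ccccc2)c1 | starting material
15 | [3,4-bis(benzyloxy)phenyl]methanol | OCc1ccc(OCc2ccccc2)c(OCc2ccccc2)c1 | intermediate
16 | 3,4-bis(benzyloxy)benzyl chloride | ClCc1ccc(OCc2ccccc2)c(OCc2ccccc2)c1 | intermediate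
17 | 3,4-bis(benzyloxy)benzylmagnesium chloride | Cl[Mg]Cc1ccc(OCc2ccccc2)c(OCc2ccccc2)c1 | intermediate
18 | (3S,5S)-5-(benzyloxy)-1-[3,4-bis(benzyloxy)phenyl]-7-[4-(benzyloxy)phenyl]heptan-3-ol | O[C@@H](CCc1ccc(OCc2ccccc2)c(OCc2ccccc2)c1)C[C@@H](OCc1ccccc1)CCc1ccc(OCc2ccccc2)cc1 | intermediate
19 | (3S,5S)-5-(benzyloxy)-1-[3,4-bis(benzyloxy)phenyl]-7-[4-(benzyloxy)phenyl]heptan-3-yl acetate | CC(=O)O[C@@H](CCc1ccc(OCc2ccccc2)c(OCc2ccccc2)c1)C[C@@H](OCc1ccccc1)CCc1ccc(OCc2ccccc2)cc1 | intermediate
20 | (3S,5S)-1-(3,4-dihydroxyphenyl)-5-hydroxy-7-(4-hydroxyphenyl)heptan-3-yl acetate | CC(=O)O[C@@H](CCc1ccc(O)c(O)c1)C[C@@H](O)CCc1ccc(O)cc1 | target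

**Step count and risks**

Total steps: 11. Longest linear sequence: 9 steps (steps 1, 2, 3, 4, 5, 6, 9, 10, 11); steps 7 and 8 form the side branch to 16.

Steps most likely to fail:

1. Step 9. Magnesium insertion into the very electron-rich benzylic chloride 16 may be overtaken by Wurtz homocoupling, so that too little Grignard reagent remains for a clean opening of 13. The fallback sets out from 14 and 13 and comes back at 18; it replaces the Grignard reagent by an acyl-anion equivalent and makes steps 7 and 8 unnecessary. Aldehyde 14 is condensed with propane-1,3-dithiol (BF3·OEt2, CH2Cl2, 0 °C) to 2-[3,4-bis(benzyloxy)phenyl]-1,3-dithiane F1. F1 is deprotonated (n-BuLi, THF, −78 → −20 °C) and 13 is added, the anion opening the oxirane at its CH2 carbon to give (2R,4S)-4-(benzyloxy)-1-{2-[3,4-bis(benzyloxy)phenyl]-1,3-dithian-2-yl}-6-[4-(benzyloxy)phenyl]hexan-2-ol F2. Desulfurisation with Raney nickel deactivated by brief reflux in acetone (EtOH, rt) should then deliver 18; any benzyl ether lost here is harmless as long as the O5 ether survives until step 10, because step 11 removes them all.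

2. Step 5. The benzylic Grignard reagent may open both oxiranes (loss of mono-selectivity) and may be depleted by homocoupling while it is made. The fallback sets out from 10 and 9 and comes back at 12; it uses a sulfone-stabilised benzylic anion. Chloride 10 and PhSO2Na (DMF, 60 °C) give 1-(benzyloxy)-4-[(phenylsulfonyl)methyl]benzene F3. F3 is deprotonated (n-BuLi, THF, −78 °C) and added as the limiting component to excess 9 with BF3·OEt2 at −78 °C, giving (2R)-4-[4-(benzyloxy)phenyl]-1-[(2R)-oxiran-2-yl]-4-(phenylsulfonyl)butan-2-ol F4 as a mixture of C4 epimers. Reductive desulfonylation (Na(Hg), Na2HPO4, MeOH, −20 °C) removes the sulfonyl group and that stereocentre and returns 12.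

3. Step 3. Selectivity may erode if the chloromethyl groups compete with the carbonyls for ruthenium, and hydrodechlorination or catalyst deactivation by traces of HCl may lower conversion. The fallback sets out from 4 and comes back at 9; it replaces the catalyst-controlled reduction by resolution and can deliver at most about one quarter of the material. Reduction of 4 with NaBH4 (MeOH, 0 °C) gives 1,5-dichloropentane-2,4-diol as a mixture of racemic anti and meso isomers F5. KOH in Et2O closes this to 1,2:4,5-diepoxypentane as the stereoisomer mixture F6. Hydrolytic kinetic resolution with water and the antipode of (salen)Co(OAc) (trivalent cobalt) that hydrolyses S-configured alkyloxiranes should leave only the R,R isomer with both oxiranes intact; distillation from the water-soluble polyols returns 9.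

Further compounds
F1 | step 9 | 2-[3,4-bis(benzyloxy)phenyl]-1,3-dithiane | C1CSC(SC1)c1ccc(OCc2ccccc2)c(OCc2ccccc2)c1
F2 | step 9 | (2R,4S)-4-(benzyloxy)-1-{2-[3,4-bis(benzyloxy)phenyl]-1,3-dithian-2-yl}-6-[4-(benzyloxy)phenyl]hexan-2-ol | O[C@@H](CC1(SCCCS1)c1ccc(OCc2ccccc2)c(OCc2ccccc2)c1)C[C@@H](OCc1ccccc1)CCc1ccc(OCc2ccccc2)cc1
F3 | step 5 | 1-(benzyloxy)-4-[(phenylsulfonyl)methyl]benzene | O=S(=O)(Cc1ccc(OCc2ccccc2)cc1)c1ccccc1
F4 | step 5 | (2R)-4-[4-(benzyloxy)phenyl]-1-[(2R)-oxiran-2-yl]-4-(phenylsulfonyl)butan-2-ol (C4 epimers) | O[C@@H](CC(c1ccc(OCc2ccccc2)cc1)S(=O)(=O)c1ccccc1)C[C@@H]1CO1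
F5 | step 3 | 1,5-dichloropentane-2,4-diol (racemic anti and meso) | OC(CCl)CC(O)CCl
F6 | step 3 | 1,2:4,5-diepoxypentane (stereoisomer mixture) | C1OC1CC1CO1
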